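The readings stem from a simulated flask from invented constants, and the scatter is random.

I began from a one-step world, with substrate meeting a nucleophile directly, but at 2.00 min the north-west and south-east runs, both at 10 °C, read about the same substrate, 26 % and 26 %, from charges of 0.089 M and 0.067 M. So I took substrate to fall by first order to an intermediate, which the two nucleophiles then share out by their concentrations at the moment of capture.

| flask | substrate | first nucleophile | second nucleophile | temperature | remark | time |
|---|---|---|---|---|---|---|
| north-west | 0.089 M | 1.05 equiv | 2 equiv | 10 °C | run made earlier |  |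
| north-east | 0.044 M | 1.05 equiv | 2 equiv | 25 °C | run made earlier |  |
| south-east | 0.067 M | 1.05 equiv | 2 equiv | 10 °C | run made earlier |  |
| beta | 0.089 M | 1.05 equiv | 2.00 equiv (fed, over 2.0 min) | 25 °C | all else is in the flask from the start; the feed brings no volume worth counting | 3.0 min |
| zeta | 0.089 M (fed, over 2.0 min) | 1.05 equiv | 2.00 equiv |  | the addition at −5 °C, then warmed to 25 °C; the feed brings no volume worth counting | 3.0 min |
| eta | 0.089 M | 1.05 equiv | 2.00 equiv | 25 °C | everything together at the start | 3.0 min |
| epsilon | 0.089 M (fed, over 2.0 min) | 1.05 equiv | 2.00 equiv | 25 °C | all else is in the flask from the start; the feed brings no volume worth counting | 3.0 min |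

| run | time / min | target / % | other capture product / % | substrate / % |
|---|---|---|---|---|
| north-west | 0.333 | 9 | 4 | 76 |
| north-west | 1.00 | 22 | 15 | 46 |
| north-west | 2.00 | 28 | 23 | 26 |
| north-west | 3.00 | 37 | 29 | 18 |
| north-west | 4.00 | 35 | 33 | 14 |
| north-west | 5.00 | 41 | 34 | 8 |
| north-west | 6.00 | 43 | 37 | 8 |
| north-east | 0.167 | 15 | 14 | 55 |
| north-east | 0.333 | 20 | 21 | 30 |
| north-east | 0.667 | 31 | 30 | 14 |
| north-east | 1.00 | 29 | 32 | 2 |
| north-east | 1.33 | 31 | 33 | 1 |
| north-east | 2.00 | 31 | 31 | 0 |
| north-east | 2.50 | 30 | 34 | 1 |
| south-east | 0.667 | 16 | 12 | 62 |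
| south-east | 1.33 | 24 | 19 | 39 |
| south-east | 2.00 | 29 | 23 | 26 |
| south-east | 3.00 | 35 | 30 | 19 |
| south-east | 4.00 | 33 | 33 | 11 |
| south-east | 5.00 | 38 | 33 | 8 |

(each reading ± 1.5 percentage points)

- the earlier runs were read with a standard deviation of 1.5 percentage points
- a reading or a percentage of target counts all its forms, free or not
- a reading of substrate is of its free form alone

- the flask with the highest share of target in target plus other capture product ("all alike" if they lie within 1.5 percentage points) (beta / zeta / eta / epsilon / all alike)
- share of target in target plus other capture product at the end, beta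
- share of target in target plus other capture product at the end, zeta
- share of target in target plus other capture product at the end, eta
- share of target in target plus other capture product at the end, epsilon

I carried one number, the capture ratio S (a selectivity factor): target over other capture product, multiplied by c(second nucleophile) over c(first nucleophile). The north-east run at 2.00 min, with the nucleophiles taken as charged, reads S = 1.90. With both nucleophiles taken as charged, as they stand at the start of eta, epsilon and zeta, S as read at 25 °C gives a share of 50.0 %.

Beta differs. The north-east run's reading of 30 % substrate at 0.333 min gives a mean substrate life of 0.277 min, shorter than the feed of 2.0 min. So I reckoned that the average capture in beta meets about 0.277 equiv of second nucleophile. Holding first nucleophile at its charge, I reckoned a share of 87.9 % for beta.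

The forecast named beta, with 85 % for beta, 49 % for zeta, 48 % for eta and 48 % for epsilon, holding that “In beta the second nucleophile is starved”. My figure for beta ran higher than its figure.

The flasks gave 82.7 % for beta, the highest, then 52.0 % for eta, 52.0 % for epsilon and 51.8 % for zeta.

    first nucleophile + intermediate → target (k = 31.7 L mol⁻¹ s⁻¹, Ea = 38.0 kJ mol⁻¹)
    crystals ⇌ target, rate k2*(cs2 - [target]) while solid is left; crystals form when [target] > cs2 (solubility = 17.0 mM, k = 0.476 s⁻¹)
    intermediate → solvolysis product (k = 0.489 s⁻¹, Ea = 64.0 kJ mol⁻¹)
    substrate → intermediate (k = 0.0542 s⁻¹, Ea = 80.0 kJ mol⁻¹)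
    second nucleophile + intermediate → other capture product (k = 10.4 L mol⁻¹ s⁻¹, Ea = 37.0 kJ mol⁻¹)
    target ⇌ isomer of the product (K = 0.450, k = 0.106 s⁻¹, Ea = 81.0 kJ mol⁻¹, ΔH = 15.0 kJ mol⁻¹)
    substrate + target ⇌ idle adduct, settled at all times (K = 14.0 L mol⁻¹, ΔH = −39.0 kJ mol⁻¹)
    (constants at 25 °C)

Beta's 82.7 % came with 18.5 % of solvolysis product at the end, more than the 11.3 % of eta. For a flask like zeta but charged with 2.60 equiv of first nucleophile, S gives 71.2 %, and that flask ended at 75.7 %.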